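The constants are those of an exercise; what happens was integrated by code.

In a one-step world the substrate goes to target and nothing more, so I set out to reckon what the second step adds.

the same everywhere: time 6.0 min
- oak: substrate 0.050 M; partner 0.0400 M (in portions, 3, over 5.0 min); temperature 25 °C; first portion at the start, last at 5.0 min
- maple: substrate 0.050 M (fed, over 5.0 min); partner 0.0400 M; temperature 25 °C; all else is in the flask from the start; the feed brings no volume worth counting
- elm: substrate 0.050 M; partner 0.0400 M; temperature 25 °C; everything together at the start
- larch: substrate 0.050 M; partner 0.0400 M (fed, over 5.0 min); the addition at −5 °C, then warmed to 25 °C; the feed brings no volume worth counting

    substrate + partner → target + by-product (k1 = 2.71 /M/s, Ea1 = 40.0 kJ/mol)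
    substrate + by-product → side product (k2 = 0.0467 /M/s, Ea2 = 39.0 kJ/mol)
    substrate + target ⇌ idle adduct, settled at all times (K3 = 94 /M, ΔH3 = −60.0 kJ/mol)
    (constants at 25 °C)

- percentages count the substrate that a species holds: one idle adduct counts as two
- target is meant together with its idle adduct
- constants are those at 25 °C; use the activation energies and enthalpies for any other temperature
- in an amount of target, one idle adduct counts as one target

- the flask that comes out highest in amount of side product, in percent of the substrate charged, or "all alike" when all lie within 1.5 percentage points (oak / maple / elm / larch / all alike)
- side product at the end, in percent of the substrate charged, oak
- side product at the end, in percent of the substrate charged, maple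
- side product at the end, in percent of the substrate charged, elm
- side product at the end, in percent of the substrate charged, larch

Steps 1 and 2 both run on free substrate, so it cancels in their ratio. Side product gained per target gained was therefore by-product over partner, divided by the selectivity factor 58.0, its value at 25 °C. Once the whole partner was in, by-product and partner summed to the partner charge, provided I neglected the by-product that step 2 eats. Let b be the fraction of partner left. The ratio then integrated, in fractions of the substrate charge, to:

side product gained = g × [ln(b before / b after) − (b before − b after)]

I called 1.38 % the leak unit: the side product won each time the partner left falls by a factor e, less that unit times the fraction of partner used.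

For elm I needed b at the end, and that needed the free substrate a. With all partner taken as target and side product set aside, the surplus substrate was 0.200 of the charge, and the adduct balance gave a by going round twice.

First pass, no target yet held in adduct: a = 0.0420

Second pass, that answer put back: a = 0.0498

Pseudo-first-order fading of partner in elm: 0.405 /min

The opening burst in elm was short: the half-life of substrate by the first step alone, the other concentrations as charged, was 0.11 min, far below the 6.0 min of the run. So I let it cost no time and guessed that it left 25.0 % of the partner. That guess was my weak link.

Partner left in elm at the end: 2.20 %

Side product in elm: 3.91 %

The forecast named oak as highest, with 8 % for oak, 2.3 % for maple, 4.1 % for elm and 2.2 % for larch. Its grounds began: "Side product competes with the main reaction in the ratio of by-product to remaining partner". My figure for elm stood lower than its figure.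

The flasks gave 8.16 % for oak, 2.23 % for maple, 4.22 % for elm and 2.12 % for larch, so oak came out highest and the forecast held. For elm I had reckoned 2.20 % of partner left at the end, and the flask held 1.6 %. With that amount the leak unit gives 4.35 % for elm. Larch, left until 25 min, took its partner from 14 % at 6.00 min down to 0.0480 %. For that stretch the leak unit adds 7.6 percentage points to the 2.12 % of larch, making 9.72 %. Larch at that time held 9.20 % of side product.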